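Target is not where this flask stops: the readings of the north run show it disappearing while more of it is being made.

| flask | starting material | free catalyst | target | time |
|---|---|---|---|---|
| south | 1.00 M | 0.00200 M |  |  |
| north-west | 0.500 M | 0.00200 M |  |  |
| south-west | 1.00 M | 0.00300 M |  |  |
| north | 1.00 M | 0.00200 M | 0.500 M |  |
| west | 1.00 M | 0.00200 M |  | 19 min |

| run | time / min | [target] / M |
|---|---|---|
| south run | 0.96 | 0.119 |
| south run | 1.9 | 0.173 |
| south run | 2.9 | 0.227 |
| south run | 3.8 | 0.268 |
| south run | 4.8 | 0.281 |
| north-west run | 0.96 | 0.014 |
| north-west run | 1.9 | 0.060 |
| north-west run | 2.9 | 0.054 |
| north-west run | 3.8 | 0.083 |
| north-west run | 4.8 | 0.095 |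
| south-west run | 0.96 | 0.125 |
| south-west run | 1.9 | 0.217 |
| south-west run | 2.9 | 0.267 |
| south-west run | 3.8 | 0.283 |
| south-west run | 4.8 | 0.305 |
| north run | 0.96 | 0.539 |
| north run | 1.9 | 0.556 |
| north run | 2.9 | 0.540 |
| north run | 3.8 | 0.535 |
| north run | 4.8 | 0.514 |

(readings scatter by 0.01 M)

- Overall: starting material -> target, with free catalyst as catalyst.
- Constant volume, constant temperature.
- A reading of a species includes what of it is bound.
- An order is taken over about fifteen percent of the charge, up and down.

* the power of [starting material] that the first rate follows, about the charge of the south run; measure it at two percent of starting material made into target (one fixed amount of target, the same in the runs compared)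
* the power of [free catalyst] that the first rate follows, about the charge of the south run; measure it at two percent of starting material made into target
* target in the west run at 19 min, as a share of the starting material charged

The north and south runs have the same starting material and free catalyst and differ by 0.500 M of added target, so I subtract the south readings from the north ones. I assume that added target leaves formation alone, and what remains is then the survival of that added target. At 4.8 min the gap is 0.233 M.

> loss constant = ln(added target / gap) / time = 0.159 /min

This loss constant is the fraction of target lost per minute. As a check, it predicts a gap of 0.315 M at 2.9 min, and the readings there give 0.313 M.

Now the ladder, fastest rung first. Target lives 6.29 min. The first reading of the south run gives a formation rate of 0.124 M/min, so the charge over that rate, the use-up time, is 8.07 min, which is longer than the lifetime of target. The north-west run, charged with 0.500 M, has made less target by 4.8 min than the south run has by 0.96 min, so I take formation as following the square of starting material. The west run has the charge of the south run, and for its 19 min I reckon: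

> starting material left = charge / (1 + time / use-up time) = 0.298 M
> formation = first rate × (left / charge) squared = 0.0110 M/min
> fractional fall of formation = 0.0739 /min

That fall takes 13.5 min per e-fold, slower than the lifetime of target. On this top rung, target in the west run behaves as an intermediate in a quasi-steady state, trailing its own formation:

> target = formation / (loss constant − fall) = 0.129 M

I commit to 12.9% of the charge.

The forecast gives powers of 2 and 0.5 and a west share of 26%, which is higher than mine. It reads the north run differently from me: “So target inhibits its own formation and is also slowly lost, or reverts”.

The simulation gives powers of 1.9 and 0.59 and a west share of 13.5%.

    free catalyst + starting material ⇌ catalyst-substrate complex, settled at all times (0.6810 /M)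
    catalyst-substrate complex + starting material ⇌ doubly bound catalyst, settled at all times (2.700 /M)
    doubly bound catalyst → target + catalyst-substrate complex (457.2 /min)
    2 free catalyst ⇌ resting dimer, settled at all times (28600 /M)
    target → decomposed product (0.1518 /min)

The step from target to decomposed product is the main reason for the low west share. At 19 min the west run holds 13.5% of its charge, and my loss constant, itself an estimate from the readings at 0.159 /min, reckons a loss from it of about 0.0215 M/min. The same run without that step holds 73.3% against 13.5% with it, and by that estimated constant the ratio of those shares comes to about 10.6 min of decay.

Readings and results were computed on assumed constants; scatter was added.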